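**Retrosynthetic overview**
- Isoamoritin is cut at two ring bonds at once: the C-ring O1–C2 bond (asymmetric oxa-Michael, sets C2) and the A-ring C4a–C5 bond (Claisen cyclisation/aromatisation). This leads back to an open-chain diprenylated cinnamoyl triketo ester, stored as its 4-hydroxy-2-pyrone lactone.
- The pyrone lactone comes from C-acylation of the 6-methyl carbanion of 4-hydroxy-6-methyl-3,5-diprenyl-2-pyrone with a B-ring cinnamoyl Weinreb amide.
- The diprenyl pyrone comes from methyl acetoacetate (γ,α-diprenylation, then γ-acetylation/lactonisation). The Weinreb amide comes from 3-bromo-4,5-dihydroxybenzaldehyde (4-O-methylation, Stille prenylation, HWE).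
- Ring order: the B ring is bought; a temporary pyrone ring is made and later opened; the A ring and then the C ring are formed together in the last operation.

Assumption: the quinidine-derived squaramide is taken to give the (2S) series in step 7; if the sense proves opposite, the quinine-derived pseudoenantiomer replaces it and nothing else changes.

**Route**

Step 1
Reactants: 1 3-bromo-4,5-dihydroxybenzaldehyde
Product: 2 3-bromo-5-hydroxy-4-methoxybenzaldehyde
Conditions: MeI (1.1 equiv), Li2CO3 (1.2 equiv), DMF, 40 °C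
Reagents that add atoms: iodomethane, CI
Why: The 4-OH (para to CHO, ortho to Br) is the more acidic phenol, so with one equivalent of weak base only its phenoxide forms and is methylated (regioselective Williamson ether synthesis).

Step 2
Reactants: 2 3-bromo-5-hydroxy-4-methoxybenzaldehyde
Product: 3 3-hydroxy-4-methoxy-5-(3-methylbut-2-en-1-yl)benzaldehyde
Conditions: Bu3Sn-prenyl (1.3 equiv), Pd(PPh3)4 (5 mol%), DMF, 100 °C
Reagents that add atoms: tributyl(3-methylbut-2-en-1-yl)stannane, CCCC[Sn](CCCC)(CCCC)CC=C(C)C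
Why: Migita–Kosugi–Stille coupling transfers the prenyl group through its less hindered α-carbon to give the linear prenyl arene, and the neutral conditions tolerate the free phenol and the aldehyde.

Step 3
Reactants: 3 3-hydroxy-4-methoxy-5-(3-methylbut-2-en-1-yl)benzaldehyde
Product: 4 (2E)-3-[3-hydroxy-4-methoxy-5-(3-methylbut-2-en-1-yl)phenyl]-N-methoxy-N-methylprop-2-enamide
Conditions: (EtO)2P(O)CH2C(O)N(OMe)Me (1.2 equiv), LiCl, DBU (2.5 equiv), MeCN, 0 °C to rt
Reagents that add atoms: diethyl {2-[methoxy(methyl)amino]-2-oxoethyl}phosphonate, CCOP(=O)(CC(=O)N(C)OC)OCC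
Why: Horner–Wadsworth–Emmons olefination under Masamune–Roush conditions gives the (E)-enamide from the stabilised phosphonate anion, and the meta-phenoxide does not deactivate the aldehyde.

Step 4
Reactants: 5 methyl acetoacetate
Product: 7 methyl 7-methyl-2-(3-methylbut-2-en-1-yl)-3-oxooct-6-enoate, via sodium enolate 6 (not isolated)
Conditions: NaH (1.1 equiv), THF, 0 °C; n-BuLi (1.05 equiv), 0 °C; prenyl bromide (1.0 equiv), 0 °C; then prenyl bromide (1.15 equiv), rt to 50 °C
Reagents that add atoms: 1-bromo-3-methylbut-2-ene (prenyl bromide, used twice), CC(C)=CCBr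
Why: Huckin–Weiler dianion alkylation prenylates the more basic γ-carbanion first, and the remaining α-enolate is then C-prenylated in the same flask (acetoacetic ester alkylation); the new C2 centre is racemic and disappears in step 5.

Step 5
Reactants: 7 methyl 7-methyl-2-(3-methylbut-2-en-1-yl)-3-oxooct-6-enoate
Product: 9 4-hydroxy-6-methyl-3,5-bis(3-methylbut-2-en-1-yl)-2H-pyran-2-one, via diketo ester 8 (not isolated)
Conditions: LDA (2.3 equiv), THF, –78 to 0 °C; MeC(O)N(OMe)Me (1.2 equiv), –78 to 0 °C; aq. HCl work-up, crude carried on; DBU (2 equiv), PhMe, 80 °C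
Reagents that add atoms: N-methoxy-N-methylacetamide, CC(=O)N(C)OC
Why: γ-C-Acylation of the β-keto ester dianion by a Weinreb amide (stable tetrahedral intermediate, no over-addition) is followed by DBU-mediated enol-lactonisation of the 3,5-diketo ester to the 4-hydroxy-2-pyrone, which removes both stereocentres of 8.

Step 6
Reactants: 9 4-hydroxy-6-methyl-3,5-bis(3-methylbut-2-en-1-yl)-2H-pyran-2-one; 4 (2E)-3-[3-hydroxy-4-methoxy-5-(3-methylbut-2-en-1-yl)phenyl]-N-methoxy-N-methylprop-2-enamide
Product: 10 4-hydroxy-6-{(3E)-4-[3-hydroxy-4-methoxy-5-(3-methylbut-2-en-1-yl)phenyl]-2-oxobut-3-en-1-yl}-3,5-bis(3-methylbut-2-en-1-yl)-2H-pyran-2-one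
Conditions: 9 (1.3 equiv), LDA (2.2 equiv per 9), THF, –78 °C; add 4 pre-treated with LiHMDS (1.0 equiv), –78 to 0 °C; aq. HCl
Reagents that add atoms: none
Why: The 4-oxido-6-methylpyrone dianion (vinylogous carbanion at the 6-CH3) undergoes crossed-Claisen-type C-acylation by 1,2-addition to the Weinreb amide, whose chelated tetrahedral intermediate prevents double addition while the phenoxide of 4 is a spectator.

Step 7
Reactants: 10 4-hydroxy-6-{(3E)-4-[3-hydroxy-4-methoxy-5-(3-methylbut-2-en-1-yl)phenyl]-2-oxobut-3-en-1-yl}-3,5-bis(3-methylbut-2-en-1-yl)-2H-pyran-2-one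
Product: 13 isoamoritin, via triketo ester 11 (not isolated), via chalcone 12 (not isolated)
Conditions: Mg(OMe)2 (8 equiv), MeOH, 65 °C, Ar; inverse quench into 1 M HCl/PhMe at 0 °C, dried PhMe phase used directly; 9-amino(9-deoxy)epi-quinidine 3,5-bis(trifluoromethyl)phenyl squaramide (10 mol%), PhMe, –20 °C
Reagents that add atoms: none
Why: Proposed new method: methoxide opens the lactone of 10 to the Mg-chelated triketo ester 11, whose C6 methylene (between two ketones) attacks the C1 ester in a Claisen (Dieckmann-type) cyclisation and enolises to the aromatic A ring (the competing aldol mode is reversible and unproductive because C2 carries a prenyl group and cannot aromatise); the product is expected to rest as the open chalcone polyphenoxide because the open form has one more ionisable OH, and after the cold acid quench neutral chalcone 12 closes by 6-endo oxa-Michael addition inside the chiral ion pair with the bifunctional squaramide (quinuclidine N deprotonates the non-chelated ortho-OH, squaramide N–H binds the chelated enone), which selects one enone face and sets C2 as S; the closest known reactions are the Mg(OMe)2 or alkoxide rearrangement of 6-(2-oxoalkyl)-4-hydroxy-2-pyrones and 3,5,7-triketo esters to acylphloroglucinols, and the cinchona thiourea/squaramide-catalysed intramolecular oxa-Michael cyclisation of 2'-hydroxychalcones to flavanones.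

**Compound list**
1 | 3-bromo-4,5-dihydroxybenzaldehyde | O=Cc1cc(O)c(O)c(Br)c1 | starting material
2 | 3-bromo-5-hydroxy-4-methoxybenzaldehyde | COc1c(O)cc(C=O)cc1Br | intermediate
3 | 3-hydroxy-4-methoxy-5-(3-methylbut-2-en-1-yl)benzaldehyde | COc1c(O)cc(C=O)cc1CC=C(C)C | intermediate
4 | (2E)-3-[3-hydroxy-4-methoxy-5-(3-methylbut-2-en-1-yl)phenyl]-N-methoxy-N-methylprop-2-enamide | COc1c(O)cc(/C=C/C(=O)N(C)OC)cc1CC=C(C)C | intermediate
5 | methyl acetoacetate (methyl 3-oxobutanoate) | COC(=O)CC(C)=O | starting material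
6 | sodium enolate of methyl 7-methyl-3-oxooct-6-enoate (not isolated) | COC(=O)C=C([O-])CCC=C(C)C.[Na+] | intermediate
7 | methyl 7-methyl-2-(3-methylbut-2-en-1-yl)-3-oxooct-6-enoate (racemic at C2) | COC(=O)C(CC=C(C)C)C(=O)CCC=C(C)C | intermediate
8 | methyl 2,4-bis(3-methylbut-2-en-1-yl)-3,5-dioxohexanoate (mixture of epimers and enol forms, not isolated) | COC(=O)C(CC=C(C)C)C(=O)C(CC=C(C)C)C(C)=O | intermediate
9 | 4-hydroxy-6-methyl-3,5-bis(3-methylbut-2-en-1-yl)-2H-pyran-2-one | Cc1oc(=O)c(CC=C(C)C)c(O)c1CC=C(C)C | intermediate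
10 | 4-hydroxy-6-{(3E)-4-[3-hydroxy-4-methoxy-5-(3-methylbut-2-en-1-yl)phenyl]-2-oxobut-3-en-1-yl}-3,5-bis(3-methylbut-2-en-1-yl)-2H-pyran-2-one | COc1c(O)cc(/C=C/C(=O)Cc2oc(=O)c(CC=C(C)C)c(O)c2CC=C(C)C)cc1CC=C(C)C | intermediate
11 | methyl (8E)-9-[3-hydroxy-4-methoxy-5-(3-methylbut-2-en-1-yl)phenyl]-2,4-bis(3-methylbut-2-en-1-yl)-3,5,7-trioxonon-8-enoate (Mg chelate, epimer/enol mixture, not isolated) | COC(=O)C(CC=C(C)C)C(=O)C(CC=C(C)C)C(=O)CC(=O)/C=C/c1cc(O)c(OC)c(CC=C(C)C)c1 | intermediate
12 | (2E)-3-[3-hydroxy-4-methoxy-5-(3-methylbut-2-en-1-yl)phenyl]-1-[2,4,6-trihydroxy-3,5-bis(3-methylbut-2-en-1-yl)phenyl]prop-2-en-1-one (not isolated) | COc1c(O)cc(/C=C/C(=O)c2c(O)c(CC=C(C)C)c(O)c(CC=C(C)C)c2O)cc1CC=C(C)C | intermediate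
13 | isoamoritin, (2S)-5,7-dihydroxy-2-[3-hydroxy-4-methoxy-5-(3-methylbut-2-en-1-yl)phenyl]-6,8-bis(3-methylbut-2-en-1-yl)-2,3-dihydro-4H-chromen-4-one | COc1c(O)cc([C@@H]2CC(=O)c3c(O)c(CC=C(C)C)c(O)c(CC=C(C)C)c3O2)cc1CC=C(C)C | target

**Totals**
Total step count: 7.
Longest linear sequence: 5 steps (1 → 2 → 3 → 4 → 10 → 13).

**Steps most likely to fail, with fallbacks**

Step 7. The hindered 3,5-diprenyl lactone may open slowly, some chalcone may close to racemic flavanone before the catalyst is present, and the ee of the catalysed closure is unproven for this substrate. The fallback sets out from 10 and obtains the stereocentre by resolution instead of asymmetric catalysis. Run the Mg(OMe)2 stage as above, then let the chalcone close under thermodynamic control (NaOAc, EtOH, 60 °C) to racemic isoamoritin F1. Resolve F1 by kinetic resolution through asymmetric transfer hydrogenation [Cp*RhCl((R,R)-TsDPEN), HCO2H/Et3N, EtOAc, rt, stopped near 55% conversion]. The (2R)-ketone is reduced to the cis-flavan-4-ol (2R,4R)-2-[3-hydroxy-4-methoxy-5-(3-methylbut-2-en-1-yl)phenyl]-6,8-bis(3-methylbut-2-en-1-yl)-3,4-dihydro-2H-chromene-4,5,7-triol F2, which is separated by chromatography. The unreacted (2S)-flavanone is the point of return, at 13 (at most 50%).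

Step 6. The dianion of 9 may add 1,4 to the enamide, or react sluggishly with the phenoxide-bearing Weinreb amide. The fallback sets out from 3 (with 9 as partner) and replaces acylation by aldehyde addition and oxidation. Homologate 3 with (triphenylphosphoranylidene)acetaldehyde (PhMe, 80 °C) to the enal (2E)-3-[3-hydroxy-4-methoxy-5-(3-methylbut-2-en-1-yl)phenyl]prop-2-enal F3. Add the dianion of 9 (LDA, THF, –78 °C) 1,2 to F3 (phenol pre-deprotonated) to give the racemic allylic alcohol 4-hydroxy-6-{(3E)-2-hydroxy-4-[3-hydroxy-4-methoxy-5-(3-methylbut-2-en-1-yl)phenyl]but-3-en-1-yl}-3,5-bis(3-methylbut-2-en-1-yl)-2H-pyran-2-one F4. Oxidise F4 with MnO2 (CH2Cl2, rt) to return at 10; step 3 is then not needed.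

Step 2. The Stille prenyl transfer may give some branched (1,1-dimethylallyl) isomer or stall on the ortho-methoxy bromide. The fallback sets out from 2 and builds the prenyl group in two stages. Couple 2 with allyltributylstannane (Pd(PPh3)4, DMF, 100 °C), which has no regiochemical ambiguity, to give 3-hydroxy-4-methoxy-5-(prop-2-en-1-yl)benzaldehyde F5. Convert F5 by olefin cross-metathesis with excess 2-methylbut-2-ene (Grubbs II, CH2Cl2, 40 °C) to return at 3.

**Further compounds**
F1 | step 7 | racemic isoamoritin, (2RS)-5,7-dihydroxy-2-[3-hydroxy-4-methoxy-5-(3-methylbut-2-en-1-yl)phenyl]-6,8-bis(3-methylbut-2-en-1-yl)-2,3-dihydro-4H-chromen-4-one | COc1c(O)cc(C2CC(=O)c3c(O)c(CC=C(C)C)c(O)c(CC=C(C)C)c3O2)cc1CC=C(C)C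
F2 | step 7 | (2R,4R)-2-[3-hydroxy-4-methoxy-5-(3-methylbut-2-en-1-yl)phenyl]-6,8-bis(3-methylbut-2-en-1-yl)-3,4-dihydro-2H-chromene-4,5,7-triol | COc1c(O)cc([C@H]2C[C@@H](O)c3c(O)c(CC=C(C)C)c(O)c(CC=C(C)C)c3O2)cc1CC=C(C)C
F3 | step 6 | (2E)-3-[3-hydroxy-4-methoxy-5-(3-methylbut-2-en-1-yl)phenyl]prop-2-enal | COc1c(O)cc(/C=C/C=O)cc1CC=C(C)C
F4 | step 6 | racemic 4-hydroxy-6-{(3E)-2-hydroxy-4-[3-hydroxy-4-methoxy-5-(3-methylbut-2-en-1-yl)phenyl]but-3-en-1-yl}-3,5-bis(3-methylbut-2-en-1-yl)-2H-pyran-2-one | COc1c(O)cc(/C=C/C(O)Cc2oc(=O)c(CC=C(C)C)c(O)c2CC=C(C)C)cc1CC=C(C)C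
F5 | step 2 | 3-hydroxy-4-methoxy-5-(prop-2-en-1-yl)benzaldehyde | COc1c(O)cc(C=O)cc1CC=C
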